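**Strategy.** Atom numbers are those of the target skeleton (ring C5–C10, C1/C2 epoxide, C14 methyl). The cyclohexane is disconnected at C5–C10 to the cycloheptanone ring of a furan-derived 8-oxabicyclo[3.2.1]octenone, in which the ketone carbon is the future C1. A quasi-Favorskii (semibenzilic) ring contraction exploits the C10(Me)–C1 quaternary unit: a carbanion adds to the ketone, C5 migrates to C10 with loss of chloride, and the ring shrinks by the carbon that becomes the epoxide CH. The precursor is the enantioenriched α-chloro-α-methyl ketone carrying the C5 side chain; its oxygen bridge later gives C6–O, a syn SN2′ vinylation C7, and dihydroxylation C8/C9.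

Key step: step 5

Remark: ketone 1 (the [4+3] cycloadduct of furan and the parent oxyallyl cation) is taken as commercially available; in the names, β is the face of the oxygen bridge (the C6–O face of the target) and α the opposite face.

Step 1
Reactants: 1 8-oxabicyclo[3.2.1]oct-6-en-3-one
Product: 2 3-(trimethylsilyloxy)-8-oxabicyclo[3.2.1]octa-2,6-diene (C1=C10 silyl enol ether; one enantiomer)
Conditions: lithium bis[(S)-1-phenylethyl]amide, LiCl, TMSCl (internal quench), THF, −100 °C
Reagents that add atoms: chlorotrimethylsilane C[Si](C)(C)Cl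
Why: Desymmetrising deprotonation of a meso ketone by a chiral lithium amide with internal silyl quench is a known reaction type for this bicyclic ketone; the base enantiomer (its antipode would give ent-2) selects the enantiotopic CH2 that becomes C10 and so fixes the absolute sense of the bridgeheads C6 and C9 for the whole route.

Step 2
Reactants: 2 silyl enol ether
Product: 3 2β-chloro-8-oxabicyclo[3.2.1]oct-6-en-3-one (chloride on C10; axial)
Conditions: NCS, THF, −78 → 0 °C
Reagents that add atoms: N-chlorosuccinimide O=C1CCC(=O)N1Cl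
Why: Electrophilic α-chlorination of a silyl enol ether should place chlorine regiospecifically on the enol ether carbon C10 from the oxygen-bridge face; the C10 configuration does not matter because C10 is enolised again in step 3.

Step 3
Reactants: 3 α-chloro ketone
Product: 5 2α-chloro-2β-methyl-8-oxabicyclo[3.2.1]oct-6-en-3-one (C10: methyl axial/β; chloride equatorial/α), via lithium chloro-enolate 4 (not isolated)
Conditions: LiHMDS, THF/DMPU, −78 °C; MeI, −78 → −40 °C
Reagents that add atoms: iodomethane CI
Why: The C–H flanked by carbonyl and chlorine is the most acidic, and kinetic C-methylation of the chloro enolate (enolate alkylation) should occur on the β face, anti to the etheno bridge, which makes the methyl axial (β) and the chloride equatorial (α) at the new quaternary stereocentre C10.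

Step 4
Reactants: 5 chloro methyl ketone
Product: 7 4β-[2-(tert-butyldimethylsilyloxy)ethyl]-2α-chloro-2β-methyl-8-oxabicyclo[3.2.1]oct-6-en-3-one (C5 side chain axial/β), via lithium enolate 6 (not isolated)
Conditions: LDA, THF, −78 °C; TBSOCH2CH2OTf (from TBSOCH2CH2OH, Tf2O, 2,6-lutidine, CH2Cl2, −78 °C), −78 → −40 °C
Reagents that add atoms: 2-(tert-butyldimethylsilyloxy)ethyl trifluoromethanesulfonate CC(C)(C)[Si](C)(C)OCCOS(=O)(=O)C(F)(F)F
Why: Only C5 can still be enolised, and alkylation of this kinetic enolate with the reactive primary triflate (enolate alkylation) should again occur from the β face because the α face is screened by the etheno bridge, so the side chain becomes axial (β, cis to the C10 methyl) and is not equilibrated since the remaining α-hydrogen is equatorial.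

Step 5
Reactants: 7 α-chloro-α-methyl-α′-alkyl ketone
Product: 9 1-{exo-3-[2-(tert-butyldimethylsilyloxy)ethyl]-exo-2-methyl-7-oxabicyclo[2.2.1]hept-5-en-2-yl}-2-(phenylthio)ethanone (C10: methyl exo/β and acyl endo/α; C5 side chain exo/β), via lithium alkoxide 8 (not isolated)
Conditions: PhSMe, n-BuLi, TMEDA, THF, 0 °C (gives PhSCH2Li); 7 added at −78 °C; warm to rt
Reagents that add atoms: (phenylthio)methyllithium [Li]CSc1ccccc1
Why: PhSCH2Li adds to the C1 ketone on the face opposite the two β-axial groups, and in the chair pyranone (the conformer that reacts) the alkoxide has its C1–C5 bond antiperiplanar to the equatorial C10–Cl bond, so that on warming C5 shifts from C1 to C10 as chloride leaves and C1 becomes the exocyclic ketone (semibenzilic mechanism). The closest known reaction type is the quasi-Favorskii ring contraction of α-halo ketone [4+3] cycloadducts triggered by organolithium or hydride addition. The six-membered carbocycle C5–C6–C7–C8–C9–C10 is closed by this suprafacial 1,2-alkyl shift, an intramolecular backside displacement at C10 (formally 3-exo-tet within the C1–C5–C10 triangle), which contracts the seven-membered ring by C1. C10 is the only new stereocentre and is set by inversion at the C–Cl carbon (methyl exo/β, acyl endo/α), while C5 migrates with retention so its side chain stays β. The step needs the ring bond, and not the alkoxide oxygen or the CH2SPh group, to displace chloride; this is secured by the equatorial chloride, to which no substituent of C1 other than C5 can be antiperiplanar in the chair. Loss of LiCl and formation of the C=O bond should make the step irreversible despite the added ring strain.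

Step 6
Reactants: 9 ring-contracted ketone
Product: 10 (1R)-alcohol: (R)-1-(the oxanorbornenyl group of 9)-2-(phenylthio)ethanol
Conditions: (R)-Me-CBS (20 mol%), BH3·SMe2, toluene, −30 °C
Reagents that add atoms: none
Why: Corey–Bakshi–Shibata reduction, in which the catalyst distinguishes the tertiary-alkyl substituent (C10) from the CH2SPh substituent of the ketone, should give the (1R)-alcohol under reagent control.

Step 7
Reactants: 10 alcohol
Product: 11 triethylsilyl ether of 10
Conditions: TESOTf, 2,6-lutidine, CH2Cl2, −78 °C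
Reagents that add atoms: triethylsilyl trifluoromethanesulfonate CC[Si](CC)(CC)OS(=O)(=O)C(F)(F)F
Why: Silylation of the hindered secondary alcohol with a silyl triflate masks C1–OH so that only the C6 alkoxide formed in step 8 is acylated.

Step 8
Reactants: 11 silyl ether
Product: 13 cyclohex-3-enyl isobutyrate (C5β CH2CH2OTBS; C6β isobutyrate; C7β vinyl; C8=C9; C10β methyl; C10α (1R)-2-(phenylthio)-1-(triethylsilyloxy)ethyl), via lithium alkoxide 12 (not isolated)
Conditions: CH2=CHLi (from (CH2=CH)4Sn, MeLi), TMEDA, Et2O, 0 °C → rt; then (i-PrCO)2O, 0 °C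
Reagents that add atoms: vinyllithium [Li]C=C; isobutyric anhydride CC(C)C(=O)OC(=O)C(C)C
Why: Syn SN2′ ring opening of the strained 7-oxanorbornene by an organolithium (exo carbolithiation of C7=C8, then β-alkoxide elimination) should place the vinyl group on C7 cis to the retained C6 oxygen (both β) and cleave C9–O, attack at C7 rather than C8 being expected because the alkoxide then develops at the less hindered C6, remote from the quaternary C10; the alkoxide is acylated in the same flask.

Step 9
Reactants: 13 isobutyrate
Product: 15 epoxy alcohol (C10α (R)-oxiranyl; C5β 2-hydroxyethyl; other groups as in 13), via sulfonium tetrafluoroborate 14 (not isolated)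
Conditions: Me3OBF4, CH2Cl2, 0 °C → rt; then TBAF, THF, 0 °C
Reagents that add atoms: none
Why: S-Methylation with Meerwein's salt turns the sulfide into a sulfonium leaving group, and fluoride then frees the C1 alkoxide, which closes the epoxide by intramolecular SN2 at the primary C2 (β-hydroxy sulfonium to epoxide) with retention at C1, while the same fluoride removes the primary TBS ether.

Step 10
Reactants: 15 epoxy alcohol
Product: 17 diol (C7β CH2CH2OH and C5β CH2CH2OH), via bis(9-BBN) adduct 16 (not isolated)
Conditions: 9-BBN (3 equiv), THF, rt; then NaBO3·4H2O, THF/H2O, rt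
Reagents that add atoms: sodium perborate [Na+].[Na+].O[B-]1(O)OO[B-](O)(O)OO1
Why: Hydroboration–oxidation with 9-BBN is chemoselective for the monosubstituted vinyl group over the cis-disubstituted ring alkene next to the quaternary C10 and should give the primary alcohol (anti-Markovnikov) without touching epoxide or ester.

Step 11
Reactants: 17 diol
Product: 18 dialdehyde (C5β CH2CHO and C7β CH2CHO)
Conditions: Dess–Martin periodinane, NaHCO3, CH2Cl2, 0 °C → rt
Reagents that add atoms: none
Why: Dess–Martin oxidation of both primary alcohols under buffered conditions should give the dialdehyde; no secondary alcohol is present and the epoxide tolerates the neutral oxidant.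

Step 12
Reactants: 18 dialdehyde
Product: 20 bis(α-methylene) dialdehyde (C5β C(=CH2)CHO and C7β C(=CH2)CHO), via bis-Mannich base 19 (not isolated)
Conditions: CH2=NMe2+ I−, Et3N, CH2Cl2, rt
Reagents that add atoms: dimethylmethyleneiminium iodide (Eschenmoser's salt) C=[N+](C)C.[I-]
Why: α-Methylenation of aldehydes with Eschenmoser's salt (Mannich reaction, then amine elimination) installs C15 and C13 in one operation on the two CH2–CHO arms, which are alike in reactivity.

Step 13
Reactants: 20 bis-enal
Product: 22 γ-lactol (C8α–O–C12 hemiacetal; C9α–OH; anomers at C12), via dihydroxy dialdehyde 21 (not isolated)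
Conditions: OsO4 (5 mol%), NMO, acetone/H2O, 0 °C → rt
Reagents that add atoms: osmium tetroxide O=[Os](=O)(=O)=O; N-methylmorpholine N-oxide C[N+]1([O-])CCOCC1
Why: Catalytic OsO4/NMO syn-dihydroxylation is selective for the isolated C8=C9 alkene over the two electron-poor enal alkenes and should occur on the α face, anti to the pseudo-axial C10 methyl, the C7 side chain and the axial C6 isobutyrate, so that C8–OH and C9–OH are both α; the C8 hydroxyl then adds to the C12 aldehyde to give the γ-lactol.

Step 14
Reactants: 22 lactol
Product: 23 CNP0496100.1 (target)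
Conditions: MnO2 (activated, excess), CH2Cl2, rt
Reagents that add atoms: none
Why: Manganese dioxide oxidises the allylic lactol to the α-methylene-γ-lactone (lactol oxidation) and should leave the non-allylic C9 alcohol, the enal, the epoxide and the ester untouched.

**Compound list**

1 | 8-oxabicyclo[3.2.1]oct-6-en-3-one (meso; ketone carbon = future C1) | O=C1C[C@@H]2C=C[C@@H](O2)C1 | starting material
2 | 3-(trimethylsilyloxy)-8-oxabicyclo[3.2.1]octa-2,6-diene (C1=C10 enol ether) | C[Si](C)(C)OC1=C[C@@H]2C=C[C@@H](O2)C1 | intermediate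
3 | 2β-chloro-8-oxabicyclo[3.2.1]oct-6-en-3-one (Cl on C10; axial) | O=C1[C@@H](Cl)[C@@H]2C=C[C@@H](O2)C1 | intermediate
4 | lithium chloro-enolate of 3 (C1=C10) | [Li]OC1=C(Cl)[C@@H]2C=C[C@@H](O2)C1 | intermediate
5 | 2α-chloro-2β-methyl-8-oxabicyclo[3.2.1]oct-6-en-3-one | O=C1[C@](C)(Cl)[C@@H]2C=C[C@@H](O2)C1 | intermediate
6 | lithium enolate of 5 (C1=C5) | C1=C(O[Li])[C@](C)(Cl)[C@@H]2C=C[C@H]1O2 | intermediate
7 | 4β-[2-(tert-butyldimethylsilyloxy)ethyl]-2α-chloro-2β-methyl-8-oxabicyclo[3.2.1]oct-6-en-3-one | O=C1[C@](C)(Cl)[C@@H]2C=C[C@@H](O2)[C@H]1CCO[Si](C)(C)C(C)(C)C | intermediate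
8 | lithium alkoxide from addition of PhSCH2Li to C1 of 7 (O β; CH2SPh α) | [Li]O[C@@]1(CSc2ccccc2)[C@](C)(Cl)[C@@H]3C=C[C@@H](O3)[C@H]1CCO[Si](C)(C)C(C)(C)C | intermediate
9 | 7-oxanorbornene ketone (C10: exo Me and endo C(=O)CH2SPh; C5: exo CH2CH2OTBS) | O=C(CSc1ccccc1)[C@]2(C)[C@@H]3C=C[C@@H](O3)[C@H]2CCO[Si](C)(C)C(C)(C)C | intermediate
10 | (1R)-alcohol of 9 | O[C@@H](CSc1ccccc1)[C@]2(C)[C@@H]3C=C[C@@H](O3)[C@H]2CCO[Si](C)(C)C(C)(C)C | intermediate
11 | triethylsilyl ether of 10 | CC[Si](CC)(CC)O[C@@H](CSc1ccccc1)[C@]2(C)[C@@H]3C=C[C@@H](O3)[C@H]2CCO[Si](C)(C)C(C)(C)C | intermediate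
12 | lithium C6-alkoxide of the ring-opened cyclohexene (C7β vinyl; C8=C9) | CC[Si](CC)(CC)O[C@@H](CSc1ccccc1)[C@]2(C)C=C[C@@H](C=C)[C@@H](O[Li])[C@H]2CCO[Si](C)(C)C(C)(C)C | intermediate
13 | C6β isobutyrate of the cyclohexene (C5β CH2CH2OTBS; C7β vinyl; C10β Me; C10α CH(OTES)CH2SPh) | CC[Si](CC)(CC)O[C@@H](CSc1ccccc1)[C@]2(C)C=C[C@@H](C=C)[C@@H](OC(=O)C(C)C)[C@H]2CCO[Si](C)(C)C(C)(C)C | intermediate
14 | S-methyl sulfonium tetrafluoroborate of 13 (both configurations at sulfur) | CC[Si](CC)(CC)O[C@@H](C[S+](C)c1ccccc1)[C@]2(C)C=C[C@@H](C=C)[C@@H](OC(=O)C(C)C)[C@H]2CCO[Si](C)(C)C(C)(C)C.F[B-](F)(F)F | intermediate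
15 | epoxy alcohol (C10α (R)-oxiranyl; C5β CH2CH2OH; C6β isobutyrate; C7β vinyl) | C1O[C@@H]1[C@]2(C)C=C[C@@H](C=C)[C@@H](OC(=O)C(C)C)[C@H]2CCO | intermediate
16 | bis(9-BBN) adduct of 15 (C12–B and O3–B) | C1O[C@@H]1[C@]2(C)C=C[C@@H](CCB3C4CCCC3CCC4)[C@@H](OC(=O)C(C)C)[C@H]2CCOB5C6CCCC5CCC6 | intermediate
17 | diol (C5β and C7β CH2CH2OH) | C1O[C@@H]1[C@]2(C)C=C[C@@H](CCO)[C@@H](OC(=O)C(C)C)[C@H]2CCO | intermediate
18 | dialdehyde (C5β and C7β CH2CHO) | C1O[C@@H]1[C@]2(C)C=C[C@@H](CC=O)[C@@H](OC(=O)C(C)C)[C@H]2CC=O | intermediate
19 | bis-Mannich base (epimers at C4 and C11) | C1O[C@@H]1[C@]2(C)C=C[C@@H](C(CN(C)C)C=O)[C@@H](OC(=O)C(C)C)[C@H]2C(CN(C)C)C=O | intermediate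
20 | bis(α-methylene) dialdehyde | C1O[C@@H]1[C@]2(C)C=C[C@@H](C(=C)C=O)[C@@H](OC(=O)C(C)C)[C@H]2C(=C)C=O | intermediate
21 | 8α,9α-dihydroxy dialdehyde (open form of 22) | C1O[C@@H]1[C@]2(C)[C@H](O)[C@H](O)[C@@H](C(=C)C=O)[C@@H](OC(=O)C(C)C)[C@H]2C(=C)C=O | intermediate
22 | γ-lactol (anomers at C12) | C=C1C(O)O[C@@H]2[C@@H]1[C@@H](OC(=O)C(C)C)[C@@H](C(=C)C=O)[C@](C)([C@@H]1CO1)[C@@H]2O | intermediate
23 | CNP0496100.1 | C=C1C(=O)O[C@@H]2[C@@H]1[C@@H](OC(=O)C(C)C)[C@@H](C(=C)C=O)[C@](C)([C@@H]1CO1)[C@@H]2O | target

Total step count: 14. Longest linear sequence: 14 steps (fully linear from 1).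

**Steps most likely to fail**

Step 5 (key step). The tetrahedral adduct 8 carries the C10 methyl and the C5 side chain 1,3-diaxial and may leave the chair for a boat pyranone. In the boat the alkoxide oxygen, not the C1–C5 bond, is antiperiplanar to C10–Cl, so epoxide closure or simple addition could take the place of ring contraction. Fallback by photochemical Wolff ring contraction, setting out from 1 and returning at 9: deprotonation of 1 with the antipodal lithium amide and TMSCl should give the isomeric silyl enol ether F1 (enolised toward C5). Cleavage with MeLi and alkylation with the triflate of step 4 should give the C5-alkylated ketone F2. Detrifluoroacetylative diazo transfer (LiHMDS, CF3CO2CH2CF3; then MsN3, Et3N) should give the α-diazo ketone F3. Irradiation in methanol should contract the ring to the 7-oxanorbornene methyl ester F4. Exo-methylation of its enolate (KHMDS, MeI, −100 °C) should give the quaternary ester F5, which competes with β-elimination of the oxygen bridge and is the weak point of this fallback. Two equivalents of PhSCH2Li should convert F5 into ketone 9.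

Step 8. Carbolithiation could occur at C8 as well as at C7 (poor regioselectivity), which would cleave C6–O instead of C9–O, or it could be slow with an alkenyllithium. Fallback from 11, returning at 13: rhodium-catalysed syn addition of a vinylboron reagent with β-oxygen elimination ([Rh(cod)Cl]2, a bulky phosphite or phosphine, 2,4,6-trivinylcyclotriboroxane–pyridine, Cs2CO3, THF/H2O) should give the cis-vinyl cyclohexenol F6, with regiochemistry steered by the ligand; acylation of F6 with isobutyryl chloride, pyridine and DMAP returns to 13.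

Step 4. The electrophile has to pass the axial C10 methyl on the β face, so attack from the α face (poor facial selectivity) or loss of chloride from the α′-enolate (Favorskii-type side reaction) could intervene. Fallback from 1, returning at 7, with the side chain introduced first: 1 is taken through the silyl enol ether F1 and the alkylated ketone F2 as in the first fallback. Kinetic deprotonation of F2 at C10 (LDA) and chlorination with NCS should give the α-chloro ketone F7. LiHMDS and MeI then methylate the chloro enolate, so the smallest electrophile is the one that has to pass the axial side chain, and the sequence rejoins the route at 7.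

**Further compounds**

F1 | step 5 | 3-(trimethylsilyloxy)-8-oxabicyclo[3.2.1]octa-2,6-diene enolised toward C5 (C1=C5) | C1=C(O[Si](C)(C)C)C[C@@H]2C=C[C@H]1O2
F2 | step 5 | 2β-[2-(tert-butyldimethylsilyloxy)ethyl]-8-oxabicyclo[3.2.1]oct-6-en-3-one (side chain on C5; axial) | O=C1C[C@@H]2C=C[C@@H](O2)[C@H]1CCO[Si](C)(C)C(C)(C)C
F3 | step 5 | α-diazo ketone (diazo on C10) of F2 | O=C1C(=[N+]=[N-])[C@@H]2C=C[C@@H](O2)[C@H]1CCO[Si](C)(C)C(C)(C)C
F4 | step 5 | methyl exo-3-[2-(tert-butyldimethylsilyloxy)ethyl]-7-oxabicyclo[2.2.1]hept-5-ene-2-carboxylate (C10 epimers) | COC(=O)C1[C@@H]2C=C[C@@H](O2)[C@H]1CCO[Si](C)(C)C(C)(C)C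
F5 | step 5 | methyl exo-3-[2-(tert-butyldimethylsilyloxy)ethyl]-exo-2-methyl-7-oxabicyclo[2.2.1]hept-5-ene-endo-2-carboxylate | COC(=O)[C@]1(C)[C@@H]2C=C[C@@H](O2)[C@H]1CCO[Si](C)(C)C(C)(C)C
F6 | step 8 | C6β-alcohol corresponding to 13 (free OH in place of the isobutyrate) | CC[Si](CC)(CC)O[C@@H](CSc1ccccc1)[C@]2(C)C=C[C@@H](C=C)[C@@H](O)[C@H]2CCO[Si](C)(C)C(C)(C)C
F7 | step 4 | 4β-[2-(tert-butyldimethylsilyloxy)ethyl]-2β-chloro-8-oxabicyclo[3.2.1]oct-6-en-3-one (Cl on C10) | O=C1[C@@H](Cl)[C@@H]2C=C[C@@H](O2)[C@H]1CCO[Si](C)(C)C(C)(C)C
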